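**Retrosynthetic overview**

1. The target comes from its 3,6,9-tris-silyl ether: the C4=C20 methylene is made last from a C4–CH2–CO2H arm (decarboxylative selenation, selenoxide elimination), and the C7–C11 bond by Michael addition of the C6-ketone enolate of a trans-hydroazulenone to a vinyl sulfone carrying C12–C17 (from (3S,4S)-hexa-1,5-diene-3,4-diol).
2. The trans-hydroazulenone comes from Grob fragmentation of a cis-anti-cis cyclopentane–cyclobutane–cyclopentane tricycle: the C6–C10 bond shared by the five-membered ring C6–C7–C8–C9–C10 and the cyclobutane C1–C5–C6–C10 is broken, so this five-membered ring takes up C1 and C5 and becomes the seven-membered ring, with C6=O and C10=C18 formed at once.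
3. Enabling feature: the tertiary oxygen on C6 and the tosyloxymethyl carbon C18 on C10 flank the C6–C10 bond (a 1,3-diol monosulfonate); until then the C6 oxygen is held in a temporary six-membered ring O–C21–C20–C4–C5–C6 (not in the target), first as an ether tether, then as a lactone that methoxide opens.
4. The tricycle comes from an intramolecular [2+2] photocycloaddition of a 3-alkoxy-2-(benzyloxymethyl)cyclopent-2-enone whose alkoxy group is the side arm of the cyclopentene ring C1–C5, bought as (1S,5R)-2-oxabicyclo[3.3.0]oct-6-en-3-one; C9 is reduced on the rigid tricycle.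
5. Ring order: cyclopentene C1–C5 (bought), cyclopentanedione C6–C10 (from a cyclobutene), cyclobutane plus tether ring (photochemistry), seven-membered ring (fragmentation); then side chain, then the C4 methylene.

Key step: step 11

Remark: locants follow the target skeleton (ring C1–C10 with C1 and C5 at the ring fusion, C18 on C10, C20 on C4, side chain C11–C17 with C19 the methyl on C11; C21 is an extra carbon on C20 that is excised in step 20); β is the face carrying O3, O6, H5 and the C7 side chain in the target, α the face of H1 and O9; the lactone, the bis-silyloxycyclobutene, the acetal, the hexadienediol and phenyl vinyl sulfone are assumed to be bought as single compounds.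

**Step 1**
Reactants: 1 (1S,5R)-2-oxabicyclo[3.3.0]oct-6-en-3-one
Product: 3 tert-butyldimethylsilyl 2-[(1R,5S)-5-(tert-butyldimethylsilyloxy)cyclopent-2-en-1-yl]acetate, via potassium 2-[(1R,5S)-5-hydroxycyclopent-2-en-1-yl]acetate 2 (not isolated)
Conditions: KOH, MeOH/H2O, rt; evaporate; TBSCl, imidazole, DMF, rt
Reagents that add atoms: potassium hydroxide [K+].[OH-]; tert-butyldimethylsilyl chloride CC(C)(C)[Si](C)(C)Cl
Why: Lactone saponification followed by exhaustive O-silylation (silyl ether and silyl ester) should block relactonization; C3 and C4 come unchanged from 1, whose cis ring fusion places O3 and C20 on the same (β) face.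

**Step 2**
Reactants: 3 tert-butyldimethylsilyl 2-[(1R,5S)-5-(tert-butyldimethylsilyloxy)cyclopent-2-en-1-yl]acetate
Product: 4 2-[(1R,5S)-5-(tert-butyldimethylsilyloxy)cyclopent-2-en-1-yl]ethan-1-ol
Conditions: LiAlH4, Et2O, 0 °C
Reagents that add atoms: none
Why: Hydride reduction of the silyl ester to the primary alcohol should leave the secondary silyl ether and the ring alkene untouched (ester reduction).

**Step 3**
Reactants: 5 1,2-bis(trimethylsilyloxy)cyclobut-1-ene; 6 benzyloxyacetaldehyde dimethyl acetal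
Product: 8 2-[(benzyloxy)methyl]cyclopentane-1,3-dione, via 2-[2-(benzyloxy)-1-methoxyethyl]-2-(trimethylsilyloxy)cyclobutan-1-one 7 (not isolated)
Conditions: BF3·OEt2, CH2Cl2, −78 °C; then CF3CO2H, rt
Reagents that add atoms: none
Why: Kuwajima–Nakamura dione synthesis: Mukaiyama aldol of the bis-silyl enediol with the acetal, then acid-induced pinacol-type acyl shift, which enlarges the cyclobutanone to the 2-substituted cyclopentane-1,3-dione.

**Step 4**
Reactants: 4 2-[(1R,5S)-5-(tert-butyldimethylsilyloxy)cyclopent-2-en-1-yl]ethan-1-ol; 8 2-[(benzyloxy)methyl]cyclopentane-1,3-dione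
Product: 9 2-[(benzyloxy)methyl]-3-{2-[(1R,5S)-5-(tert-butyldimethylsilyloxy)cyclopent-2-en-1-yl]ethoxy}cyclopent-2-en-1-one
Conditions: PPh3, DIAD, THF, 0 °C → rt
Reagents that add atoms: none
Why: Mitsunobu O-alkylation of the acidic dione enol by the primary alcohol should give the vinylogous ester (C-alkylation would have to build a quaternary carbon), and the symmetrical dione allows only one enol ether.

**Step 5**
Reactants: 9 2-[(benzyloxy)methyl]-3-{2-[(1R,5S)-5-(tert-butyldimethylsilyloxy)cyclopent-2-en-1-yl]ethoxy}cyclopent-2-en-1-one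
Product: 10 photoadduct keto ether (cyclobutane C1–C5–C6–C10 fused cis-anti-cis to cyclopentanone C6–C7–C8–C9(=O)–C10 and to cyclopentane C1–C5; oxane ring O–C21H2–C20H2–C4–C5–C6; BnOCH2 on C10; 3β-OTBS; H1 and H5 both α)
Conditions: hν (350 nm, Pyrex), degassed MeCN (5 mM), 0 °C
Reagents that add atoms: none
Why: Intramolecular enone–alkene [2+2] photocycloaddition of a 3-alkoxyenone through a four-atom tether: the first bond C6–C5 closes the six-membered oxacycle, the tether on C4 allows attack only on the alkene face cis to C20 and enforces the cis-anti-cis array, so C1, C5, C6 and C10 follow from the C4 stereocenter.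

**Step 6**
Reactants: 10 photoadduct keto ether
Product: 11 hydroxy ketone (as 10 but HOCH2 on C10)
Conditions: H2 (1 atm), Pd(OH)2/C, EtOAc, rt
Reagents that add atoms: none
Why: Hydrogenolysis of the benzyl ether; no alkene is left after the cycloaddition and the neutral medium avoids retro-aldol loss of C18.

**Step 7**
Reactants: 11 hydroxy ketone
Product: 12 9,18-diol (as 11 but C9 is a carbinol; 9-OH cis to the C10–C1 bond and trans to C18)
Conditions: Me4NBH(OAc)3, MeCN/AcOH, −20 °C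
Reagents that add atoms: none
Why: Saksena–Evans directed reduction: the C18 alkoxy(triacetoxy)borohydride delivers hydride to C9 from the convex face that carries C18, so the new hydroxyl lies cis to the C10–C1 bond, which is the 9α configuration of the target.

**Step 8**
Reactants: 12 9,18-diol
Product: 13 18-tosylate of 12 (9-OH free)
Conditions: TsCl, pyridine, CH2Cl2, 0 °C → rt
Reagents that add atoms: p-toluenesulfonyl chloride Cc1ccc(cc1)S(Cl)(=O)=O
Why: Selective sulfonylation of the primary hydroxyl over the hindered secondary one puts the nucleofuge on C18.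

**Step 9**
Reactants: 13 18-tosylate
Product: 14 9-O-TBS ether of 13
Conditions: TBSOTf, 2,6-lutidine, CH2Cl2, 0 °C
Reagents that add atoms: tert-butyldimethylsilyl trifluoromethanesulfonate CC(C)(C)[Si](C)(C)OS(=O)(=O)C(F)(F)F
Why: Silyl triflate protection of O9, so that later only the C6 oxygen can act as electron donor and RuO4 finds no free carbinol.

**Step 10**
Reactants: 14 9-O-TBS 18-tosylate
Product: 15 δ-lactone (as 14 but C21 is a carbonyl carbon: ring O–C21(=O)–C20H2–C4–C5–C6)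
Conditions: RuCl3·H2O (cat.), NaIO4, CCl4/MeCN/H2O, rt
Reagents that add atoms: sodium periodate [Na+].[O-]I(=O)(=O)=O
Why: RuO4 oxidation of a cyclic ether to the lactone at its only O–CH2 group (C21), C6 being fully substituted; silyl ethers and the sulfonate should be inert.

**Step 11**
Reactants: 15 δ-lactone
Product: 18 methyl 2-[(1αH,5βH)-3β,9α-bis(tert-butyldimethylsilyloxy)-10(18)-methylene-6-oxodecahydroazulen-4β-yl]acetate, via sodium alkoxide 16 (not isolated), via cis-fused ketone 17 (not isolated)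
Conditions: NaOMe (1.1 equiv), MeOH/THF, 0 °C → rt
Reagents that add atoms: sodium methoxide [Na+].[O-]C
Why: Methoxide opens the δ-lactone at C21 to the methyl ester and the tertiary C6 cyclobutanolate 16, in which the O–C6 lone pair, the C6–C10 bond and the antiperiplanar C18–OTs bond fragment in concert (Grob or Wharton fragmentation of a 1,3-diol monosulfonate) to give the C6 ketone, the exocyclic C10=C18 alkene and tosylate. Because the bond that breaks is shared by the cyclopentane C6–C10 and the cyclobutane, the five-membered ring takes up C1 and C5 and becomes the seven-membered ring; no ring is closed here, the closures having been made in step 5 (C6–C5 through the six-membered tether ring, then C10–C1). The closest known reactions are the base-induced fragmentation of γ-hydroxy sulfonates to medium-ring alkenyl ketones and the retro-aldol ring expansion of de Mayo photoadducts; cyclobutane strain release and the neopentyl character of C18 should suppress substitution and oxetane formation, and O9 is silylated so that only O6 can push. C1, C3 and C9 are untouched, whereas C5, which is cis in 17, is epimerized by the remaining methoxide through the C6 enolate to the trans-fused ketone 18. The trans isomer should be favoured because in 17 the C1–C10, C3–O, C4–C20 and C5–C6 bonds all lie on the β face of the cyclopentane, while in 18 C6 is trans to both neighbours. The step needs chemoselective attack at the lactone carbonyl rather than at sulfur or silicon, which the unhindered lactone and only a slight excess of methoxide (also avoiding Claisen closure between C7 and C21) should secure.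

**Step 12**
Reactants: 19 (3S,4S)-hexa-1,5-diene-3,4-diol
Product: 20 (4S,5S)-2,2-dimethyl-4,5-divinyl-1,3-dioxolane
Conditions: 2,2-dimethoxypropane, PPTS (cat.), CH2Cl2, rt
Reagents that add atoms: 2,2-dimethoxypropane COC(C)(C)OC
Why: Acetonide formation by transacetalization; the two carbinol centres become C12 and C13 of the target.

**Step 13**
Reactants: 20 (4S,5S)-2,2-dimethyl-4,5-divinyl-1,3-dioxolane (threefold excess); 21 phenyl vinyl sulfone
Product: 22 (4S,5S)-2,2-dimethyl-4-[(E)-2-(phenylsulfonyl)ethenyl]-5-vinyl-1,3-dioxolane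
Conditions: second-generation Hoveyda–Grubbs catalyst (5 mol %), CH2Cl2, 40 °C
Reagents that add atoms: none
Why: Olefin cross-metathesis with the vinyl sulfone should give the E-alkenyl sulfone; the excess of the C2-symmetric diene limits double reaction and the electron-poor product does not react on.

**Step 14**
Reactants: 22 (4S,5S)-2,2-dimethyl-4-[(E)-2-(phenylsulfonyl)ethenyl]-5-vinyl-1,3-dioxolane
Product: 23 (4S,5S)-2,2-dimethyl-4-(2-methylprop-1-en-1-yl)-5-[(E)-2-(phenylsulfonyl)ethenyl]-1,3-dioxolane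
Conditions: second-generation Grubbs catalyst (5 mol %), 2-methylbut-2-ene/CH2Cl2, 40 °C
Reagents that add atoms: 2-methylbut-2-ene CC=C(C)C
Why: Cross-metathesis of the remaining vinyl group with 2-methylbut-2-ene installs the isobutenyl end (C14–C17); the vinyl sulfone is inert.

**Step 15**
Reactants: 18 methyl 2-[(1αH,5βH)-3β,9α-bis(tert-butyldimethylsilyloxy)-10(18)-methylene-6-oxodecahydroazulen-4β-yl]acetate; 23 (4S,5S)-2,2-dimethyl-4-(2-methylprop-1-en-1-yl)-5-[(E)-2-(phenylsulfonyl)ethenyl]-1,3-dioxolane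
Product: 26 methyl 2-[(1αH,5βH,7αH)-3β,9α-bis(tert-butyldimethylsilyloxy)-7-{(1R)-1-[(4S,5S)-2,2-dimethyl-5-(2-methylprop-1-en-1-yl)-1,3-dioxolan-4-yl]-2-(phenylsulfonyl)ethyl}-10(18)-methylene-6-oxodecahydroazulen-4β-yl]acetate, via lithium enolate 24 (not isolated), via lithiated sulfone adduct 25 (not isolated)
Conditions: LiN(i-Pr)2, THF, −78 °C; then 23, THF, −78 → −40 °C; AcOH, −78 °C
Reagents that add atoms: none
Why: Michael addition of the kinetic lithium enolate (deprotonation at the C7 methylene, not the C5 methine) to the γ-alkoxy vinyl sulfone: axial attack on the β face of C7, trans to the C5–C4 bond and to the 9α-silyloxy group, sets C7, attack anti to the C12–O bond (Felkin–Anh) sets C11, and the cold quench precedes enolate equilibration.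

**Step 16**
Reactants: 26 Michael adduct (6-ketone)
Product: 27 6β-alcohol of 26
Conditions: LiBH(s-Bu)3, THF, −78 °C; then H2O
Reagents that add atoms: none
Why: Bulky hydride should attack the C6 ketone from the α face, opposite the C7 side chain, giving the 6β-alcohol cis to the side chain (selectride reduction of a 2-substituted cycloalkanone); ester and sulfone are inert at −78 °C.

**Step 17**
Reactants: 27 6β-alcohol
Product: 28 3β,6β,9α-tris(tert-butyldimethylsilyl) ether
Conditions: TBSOTf, 2,6-lutidine, CH2Cl2, 0 °C → rt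
Reagents that add atoms: tert-butyldimethylsilyl trifluoromethanesulfonate CC(C)(C)[Si](C)(C)OS(=O)(=O)C(F)(F)F
Why: Silyl triflate protection of the hindered 6β-hydroxyl, so that later only the side-chain diol is acetylated.

**Step 18**
Reactants: 28 tris-silyl ether sulfone
Product: 29 methyl 2-[(1αH,5βH,7αH)-3β,6β,9α-tris(tert-butyldimethylsilyloxy)-7-{(1R)-1-[(4S,5S)-2,2-dimethyl-5-(2-methylprop-1-en-1-yl)-1,3-dioxolan-4-yl]ethyl}-10(18)-methylenedecahydroazulen-4β-yl]acetate
Conditions: Na(Hg), Na2HPO4, MeOH/THF, −20 °C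
Reagents that add atoms: none
Why: Reductive desulfonylation turns the phenylsulfonylmethyl group into the C19 methyl group; the oxygen on C12 is γ to the sulfone carbon, so no Julia-type elimination can occur.

**Step 19**
Reactants: 29 methyl ester
Product: 30 carboxylic acid of 29 (C21 acid)
Conditions: LiOH, THF/MeOH/H2O, rt; then 1 M HCl to pH 4, 0 °C
Reagents that add atoms: lithium hydroxide [Li+].[OH-]
Why: Saponification of the unhindered methyl ester; secondary silyl ethers and the acetonide should survive.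

**Step 20**
Reactants: 30 carboxylic acid
Product: 32 4β-[(phenylselanyl)methyl] compound (C21 lost; C20–SePh), via thiohydroxamate ester 31 (not isolated)
Conditions: 1-hydroxypyridine-2(1H)-thione, DCC, DMAP (cat.), CH2Cl2, 0 °C, dark; then PhSeSePh (excess), hν (tungsten lamp), rt
Reagents that add atoms: diphenyl diselenide c1ccc(cc1)[Se][Se]c1ccccc1
Why: Barton decarboxylation: photolysis of the O-acyl thiohydroxamate releases CO2 and the primary C20 radical, which the excess diselenide should trap faster than it can add to the C10 methylene.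

**Step 21**
Reactants: 32 selenide
Product: 34 4(20),10(18)-bis-methylene tris-silyl ether acetonide, via selenoxide 33 (not isolated)
Conditions: NaIO4, NaHCO3, THF/MeOH/H2O, 0 → 40 °C
Reagents that add atoms: none
Why: Selenide oxidation and syn selenoxide elimination; the only β-hydrogen is on C4, so the exocyclic C4=C20 alkene must form, and no peracid is present to touch the other alkenes.

**Step 22**
Reactants: 34 bis-methylene acetonide
Product: 35 12,13-diol
Conditions: PPTS (cat.), MeOH, 40 °C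
Reagents that add atoms: none
Why: Acid-catalysed transacetalization with methanol should cleave the strained trans-dioxolane while the secondary silyl ethers remain.

**Step 23**
Reactants: 35 12,13-diol
Product: 36 12,13-diacetate
Conditions: Ac2O, pyridine, DMAP (cat.), CH2Cl2, rt
Reagents that add atoms: acetic anhydride CC(=O)OC(C)=O
Why: Acetylation of the only free hydroxyls (C12 and C13).

**Step 24**
Reactants: 36 12,13-diacetate
Product: 37 CNP0172457.2 (1R,3S,5S,6R,7S,9R,11R,12S,13S in the numbering of the remark)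
Conditions: HF·pyridine, pyridine/THF, 0 °C → rt
Reagents that add atoms: none
Why: Buffered fluoride cleavage of the three silyl ethers should leave the acetates and both allylic alcohols intact (desilylation).

**Compound list**

1 | (1S,5R)-2-oxabicyclo[3.3.0]oct-6-en-3-one | O=C1C[C@@H]2C=CC[C@@H]2O1 | starting material
2 | potassium 2-[(1R,5S)-5-hydroxycyclopent-2-en-1-yl]acetate | [K+].[O-]C(=O)C[C@@H]1C=CC[C@@H]1O | intermediate
3 | tert-butyldimethylsilyl 2-[(1R,5S)-5-(tert-butyldimethylsilyloxy)cyclopent-2-en-1-yl]acetate | CC(C)(C)[Si](C)(C)OC(=O)C[C@@H]1C=CC[C@@H]1O[Si](C)(C)C(C)(C)C | intermediate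
4 | 2-[(1R,5S)-5-(tert-butyldimethylsilyloxy)cyclopent-2-en-1-yl]ethan-1-ol | OCC[C@@H]1C=CC[C@@H]1O[Si](C)(C)C(C)(C)C | intermediate
5 | 1,2-bis(trimethylsilyloxy)cyclobut-1-ene | C[Si](C)(C)OC1=C(O[Si](C)(C)C)CC1 | starting material
6 | benzyloxyacetaldehyde dimethyl acetal | COC(COCc1ccccc1)OC | starting material
7 | 2-[2-(benzyloxy)-1-methoxyethyl]-2-(trimethylsilyloxy)cyclobutan-1-one (diastereomer mixture) | O=C1CCC1(O[Si](C)(C)C)C(OC)COCc1ccccc1 | intermediate
8 | 2-[(benzyloxy)methyl]cyclopentane-1,3-dione | O=C1CCC(=O)C1COCc1ccccc1 | intermediate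
9 | 2-[(benzyloxy)methyl]-3-{2-[(1R,5S)-5-(tert-butyldimethylsilyloxy)cyclopent-2-en-1-yl]ethoxy}cyclopent-2-en-1-one | O=C1CCC(OCC[C@@H]2C=CC[C@@H]2O[Si](C)(C)C(C)(C)C)=C1COCc1ccccc1 | intermediate
10 | photoadduct keto ether (cis-anti-cis cyclopentanone–cyclobutane–cyclopentane, oxane tether, 10-CH2OBn, 3β-OTBS, 1αH, 5αH) | C1C[C@@H]2[C@@H]3[C@@]4(O1)CCC(=O)[C@@]4(COCc5ccccc5)[C@@H]3C[C@@H]2O[Si](C)(C)C(C)(C)C | intermediate
11 | hydroxy ketone (10 with CH2OH on C10) | C1C[C@@H]2[C@@H]3[C@@]4(O1)CCC(=O)[C@@]4(CO)[C@@H]3C[C@@H]2O[Si](C)(C)C(C)(C)C | intermediate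
12 | 9,18-diol (9-OH cis to the C10–C1 bond) | C1C[C@@H]2[C@@H]3[C@@]4(O1)CC[C@@H](O)[C@@]4(CO)[C@@H]3C[C@@H]2O[Si](C)(C)C(C)(C)C | intermediate
13 | 18-tosylate of 12 | C1C[C@@H]2[C@@H]3[C@@]4(O1)CC[C@@H](O)[C@@]4(COS(=O)(=O)c5ccc(C)cc5)[C@@H]3C[C@@H]2O[Si](C)(C)C(C)(C)C | intermediate
14 | 9-O-TBS ether of 13 | C1C[C@@H]2[C@@H]3[C@@]4(O1)CC[C@@H](O[Si](C)(C)C(C)(C)C)[C@@]4(COS(=O)(=O)c5ccc(C)cc5)[C@@H]3C[C@@H]2O[Si](C)(C)C(C)(C)C | intermediate
15 | δ-lactone (14 with C21=O) | O=C1C[C@@H]2[C@@H]3[C@@]4(O1)CC[C@@H](O[Si](C)(C)C(C)(C)C)[C@@]4(COS(=O)(=O)c5ccc(C)cc5)[C@@H]3C[C@@H]2O[Si](C)(C)C(C)(C)C | intermediate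
16 | sodium C6 cyclobutanolate methyl ester | [Na+].COC(=O)C[C@@H]1[C@@H]2[C@@]3([O-])CC[C@@H](O[Si](C)(C)C(C)(C)C)[C@@]3(COS(=O)(=O)c4ccc(C)cc4)[C@@H]2C[C@@H]1O[Si](C)(C)C(C)(C)C | intermediate
17 | methyl 2-[(1αH,5αH)-3β,9α-bis(tert-butyldimethylsilyloxy)-10(18)-methylene-6-oxodecahydroazulen-4β-yl]acetate (cis-fused) | COC(=O)C[C@@H]1[C@@H]2C(=O)CC[C@@H](O[Si](C)(C)C(C)(C)C)C(=C)[C@@H]2C[C@@H]1O[Si](C)(C)C(C)(C)C | intermediate
18 | methyl 2-[(1αH,5βH)-3β,9α-bis(tert-butyldimethylsilyloxy)-10(18)-methylene-6-oxodecahydroazulen-4β-yl]acetate (trans-fused) | COC(=O)C[C@@H]1[C@H]2C(=O)CC[C@@H](O[Si](C)(C)C(C)(C)C)C(=C)[C@@H]2C[C@@H]1O[Si](C)(C)C(C)(C)C | intermediate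
19 | (3S,4S)-hexa-1,5-diene-3,4-diol | C=C[C@H](O)[C@@H](O)C=C | starting material
20 | (4S,5S)-2,2-dimethyl-4,5-divinyl-1,3-dioxolane | C=C[C@@H]1OC(C)(C)O[C@H]1C=C | intermediate
21 | phenyl vinyl sulfone | C=CS(=O)(=O)c1ccccc1 | starting material
22 | (4S,5S)-2,2-dimethyl-4-[(E)-2-(phenylsulfonyl)ethenyl]-5-vinyl-1,3-dioxolane | O=S(=O)(c1ccccc1)/C=C/[C@@H]1OC(C)(C)O[C@H]1C=C | intermediate
23 | (4S,5S)-2,2-dimethyl-4-(2-methylprop-1-en-1-yl)-5-[(E)-2-(phenylsulfonyl)ethenyl]-1,3-dioxolane | O=S(=O)(c1ccccc1)/C=C/[C@@H]1OC(C)(C)O[C@H]1C=C(C)C | intermediate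
24 | lithium C6(O)=C7 enolate of 18 | [Li+].COC(=O)C[C@@H]1[C@H]2C([O-])=CC[C@@H](O[Si](C)(C)C(C)(C)C)C(=C)[C@@H]2C[C@@H]1O[Si](C)(C)C(C)(C)C | intermediate
25 | C19-lithiated Michael adduct | [Li+].COC(=O)C[C@@H]1[C@H]2C(=O)[C@H]([C@@H]([CH-]S(=O)(=O)c3ccccc3)[C@@H]4OC(C)(C)O[C@H]4C=C(C)C)C[C@@H](O[Si](C)(C)C(C)(C)C)C(=C)[C@@H]2C[C@@H]1O[Si](C)(C)C(C)(C)C | intermediate
26 | Michael adduct, 6-ketone, 7β side chain with CH2SO2Ph on C11 | COC(=O)C[C@@H]1[C@H]2C(=O)[C@H]([C@@H](CS(=O)(=O)c3ccccc3)[C@@H]4OC(C)(C)O[C@H]4C=C(C)C)C[C@@H](O[Si](C)(C)C(C)(C)C)C(=C)[C@@H]2C[C@@H]1O[Si](C)(C)C(C)(C)C | intermediate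
27 | 6β-alcohol of 26 | COC(=O)C[C@@H]1[C@H]2[C@H](O)[C@H]([C@@H](CS(=O)(=O)c3ccccc3)[C@@H]4OC(C)(C)O[C@H]4C=C(C)C)C[C@@H](O[Si](C)(C)C(C)(C)C)C(=C)[C@@H]2C[C@@H]1O[Si](C)(C)C(C)(C)C | intermediate
28 | 3β,6β,9α-tris(TBS) ether sulfone | COC(=O)C[C@@H]1[C@H]2[C@H](O[Si](C)(C)C(C)(C)C)[C@H]([C@@H](CS(=O)(=O)c3ccccc3)[C@@H]4OC(C)(C)O[C@H]4C=C(C)C)C[C@@H](O[Si](C)(C)C(C)(C)C)C(=C)[C@@H]2C[C@@H]1O[Si](C)(C)C(C)(C)C | intermediate
29 | desulfonylated methyl ester (C19 methyl) | COC(=O)C[C@@H]1[C@H]2[C@H](O[Si](C)(C)C(C)(C)C)[C@H]([C@@H](C)[C@@H]3OC(C)(C)O[C@H]3C=C(C)C)C[C@@H](O[Si](C)(C)C(C)(C)C)C(=C)[C@@H]2C[C@@H]1O[Si](C)(C)C(C)(C)C | intermediate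
30 | C21 carboxylic acid | OC(=O)C[C@@H]1[C@H]2[C@H](O[Si](C)(C)C(C)(C)C)[C@H]([C@@H](C)[C@@H]3OC(C)(C)O[C@H]3C=C(C)C)C[C@@H](O[Si](C)(C)C(C)(C)C)C(=C)[C@@H]2C[C@@H]1O[Si](C)(C)C(C)(C)C | intermediate
31 | 2-thioxopyridin-1(2H)-yl ester of 30 | S=c1ccccn1OC(=O)C[C@@H]2[C@H]3[C@H](O[Si](C)(C)C(C)(C)C)[C@H]([C@@H](C)[C@@H]4OC(C)(C)O[C@H]4C=C(C)C)C[C@@H](O[Si](C)(C)C(C)(C)C)C(=C)[C@@H]3C[C@@H]2O[Si](C)(C)C(C)(C)C | intermediate
32 | 4β-[(phenylselanyl)methyl] compound | c1ccccc1[Se]C[C@@H]2[C@H]3[C@H](O[Si](C)(C)C(C)(C)C)[C@H]([C@@H](C)[C@@H]4OC(C)(C)O[C@H]4C=C(C)C)C[C@@H](O[Si](C)(C)C(C)(C)C)C(=C)[C@@H]3C[C@@H]2O[Si](C)(C)C(C)(C)C | intermediate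
33 | selenoxide of 32 | O=[Se](c1ccccc1)C[C@@H]2[C@H]3[C@H](O[Si](C)(C)C(C)(C)C)[C@H]([C@@H](C)[C@@H]4OC(C)(C)O[C@H]4C=C(C)C)C[C@@H](O[Si](C)(C)C(C)(C)C)C(=C)[C@@H]3C[C@@H]2O[Si](C)(C)C(C)(C)C | intermediate
34 | 4(20),10(18)-bis-methylene 3β,6β,9α-tris(TBS) ether 12,13-acetonide | C=C1[C@H]2[C@H](O[Si](C)(C)C(C)(C)C)[C@H]([C@@H](C)[C@@H]3OC(C)(C)O[C@H]3C=C(C)C)C[C@@H](O[Si](C)(C)C(C)(C)C)C(=C)[C@@H]2C[C@@H]1O[Si](C)(C)C(C)(C)C | intermediate
35 | 12,13-diol tris(TBS) ether | C=C1[C@H]2[C@H](O[Si](C)(C)C(C)(C)C)[C@H]([C@@H](C)[C@H](O)[C@H](C=C(C)C)O)C[C@@H](O[Si](C)(C)C(C)(C)C)C(=C)[C@@H]2C[C@@H]1O[Si](C)(C)C(C)(C)C | intermediate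
36 | 12,13-diacetate tris(TBS) ether | C=C1[C@H]2[C@H](O[Si](C)(C)C(C)(C)C)[C@H]([C@@H](C)[C@H](OC(C)=O)[C@H](C=C(C)C)OC(C)=O)C[C@@H](O[Si](C)(C)C(C)(C)C)C(=C)[C@@H]2C[C@@H]1O[Si](C)(C)C(C)(C)C | intermediate
37 | CNP0172457.2 | C=C1[C@H]2[C@H](O)[C@H]([C@@H](C)[C@H](OC(C)=O)[C@H](C=C(C)C)OC(C)=O)C[C@@H](O)C(=C)[C@@H]2C[C@@H]1O | target

**Step count and risks**

Total: 24 steps. Longest linear sequence: 20 steps (steps 1, 2, 4–11 and 15–24, from lactone 1).

Steps most likely to fail:

1. Step 15. The hindered enolate may add too slowly to the β-substituted vinyl sulfone, the sulfone may instead be deprotonated at C12, the facial selectivity at C11 may be poor, or proton transfer may equilibrate C7 before the quench. Fallback from 18 and 20, returning at 29: diene 20 is cross-metathesized with tert-butyl acrylate (second-generation Hoveyda–Grubbs catalyst) to tert-butyl (E)-3-[(4S,5S)-2,2-dimethyl-5-vinyl-1,3-dioxolan-4-yl]prop-2-enoate F1 and then with 2-methylbut-2-ene to the isobutenyl enoate F2. Lithium enolate 24 is added to this γ-alkoxy enoate, a well-documented anti-selective acceptor class, to give the keto diester F3. LiBH(s-Bu)3 should give the 6β-alcohol F4 and TBSOTf the tris-silyl ether F5. TMSOTf/2,6-lutidine cleaves only the tert-butyl ester to the side-chain acid F6, whose thiohydroxamate ester F7 is photolysed with t-BuSH (Barton reductive decarboxylation) to give 29.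

2. Step 3. The pinacol-type acyl shift may stall because the migrating terminus is destabilized by the neighbouring benzyloxy group, or the benzyl ether may be lost in CF3CO2H. Fallback from 4, returning at 9: the benzyloxymethyl group is introduced after the enol ether is made. Mitsunobu reaction of 4 with commercial cyclopentane-1,3-dione gives 3-{2-[(1R,5S)-5-(tert-butyldimethylsilyloxy)cyclopent-2-en-1-yl]ethoxy}cyclopent-2-en-1-one F8; NBS brominates its electron-rich α-carbon to the 2-bromo enone F9; Stille coupling with Bu3SnCH2OBn (Pd(PPh3)4, CuI, DMF) gives 9.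

3. Step 20. Material may be lost through the light- and heat-sensitive thiohydroxamate ester, and the later elimination of the primary selenoxide may be slow enough for benzeneselenenic acid to add back to the isobutenyl group. Fallback from 30, returning at 34: direct oxidative decarboxylation (Kochi reaction: Pb(OAc)4, Cu(OAc)2, pyridine, benzene, 80 °C), in which the C20 radical is captured by divalent copper and loses the C4 hydrogen to give the exocyclic alkene in one step without selenium.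

**Further compounds**

F1 | step 15 | tert-butyl (E)-3-[(4S,5S)-2,2-dimethyl-5-vinyl-1,3-dioxolan-4-yl]prop-2-enoate | CC(C)(C)OC(=O)/C=C/[C@@H]1OC(C)(C)O[C@H]1C=C
F2 | step 15 | tert-butyl (E)-3-[(4S,5S)-2,2-dimethyl-5-(2-methylprop-1-en-1-yl)-1,3-dioxolan-4-yl]prop-2-enoate | CC(C)(C)OC(=O)/C=C/[C@@H]1OC(C)(C)O[C@H]1C=C(C)C
F3 | step 15 | keto diester Michael adduct (CH2CO2t-Bu on C11) | COC(=O)C[C@@H]1[C@H]2C(=O)[C@H]([C@@H](CC(=O)OC(C)(C)C)[C@@H]3OC(C)(C)O[C@H]3C=C(C)C)C[C@@H](O[Si](C)(C)C(C)(C)C)C(=C)[C@@H]2C[C@@H]1O[Si](C)(C)C(C)(C)C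
F4 | step 15 | 6β-alcohol of F3 | COC(=O)C[C@@H]1[C@H]2[C@H](O)[C@H]([C@@H](CC(=O)OC(C)(C)C)[C@@H]3OC(C)(C)O[C@H]3C=C(C)C)C[C@@H](O[Si](C)(C)C(C)(C)C)C(=C)[C@@H]2C[C@@H]1O[Si](C)(C)C(C)(C)C
F5 | step 15 | 6-O-TBS ether of F4 | COC(=O)C[C@@H]1[C@H]2[C@H](O[Si](C)(C)C(C)(C)C)[C@H]([C@@H](CC(=O)OC(C)(C)C)[C@@H]3OC(C)(C)O[C@H]3C=C(C)C)C[C@@H](O[Si](C)(C)C(C)(C)C)C(=C)[C@@H]2C[C@@H]1O[Si](C)(C)C(C)(C)C
F6 | step 15 | side-chain carboxylic acid (CH2CO2H on C11) | COC(=O)C[C@@H]1[C@H]2[C@H](O[Si](C)(C)C(C)(C)C)[C@H]([C@@H](CC(=O)O)[C@@H]3OC(C)(C)O[C@H]3C=C(C)C)C[C@@H](O[Si](C)(C)C(C)(C)C)C(=C)[C@@H]2C[C@@H]1O[Si](C)(C)C(C)(C)C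
F7 | step 15 | 2-thioxopyridin-1(2H)-yl ester of F6 | COC(=O)C[C@@H]1[C@H]2[C@H](O[Si](C)(C)C(C)(C)C)[C@H]([C@@H](CC(=O)On4ccccc4=S)[C@@H]3OC(C)(C)O[C@H]3C=C(C)C)C[C@@H](O[Si](C)(C)C(C)(C)C)C(=C)[C@@H]2C[C@@H]1O[Si](C)(C)C(C)(C)C
F8 | step 3 | 3-{2-[(1R,5S)-5-(tert-butyldimethylsilyloxy)cyclopent-2-en-1-yl]ethoxy}cyclopent-2-en-1-one | O=C1CCC(OCC[C@@H]2C=CC[C@@H]2O[Si](C)(C)C(C)(C)C)=C1
F9 | step 3 | 2-bromo-3-{2-[(1R,5S)-5-(tert-butyldimethylsilyloxy)cyclopent-2-en-1-yl]ethoxy}cyclopent-2-en-1-one | O=C1CCC(OCC[C@@H]2C=CC[C@@H]2O[Si](C)(C)C(C)(C)C)=C1Br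
F0 | step 20 | none | none
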